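**Plan**

- Retrosynthetic cuts, in order: the eight benzyl ethers and the C8–Br bond of the lower unit; C3–O and C4–H of the upper unit (from a C3=C4 flav-3-ene); C2–C3 together with O1–C2 of the upper ring C; the C3 methylene; the bond between C4 (upper unit) and C6 (lower unit).
- Forward: both rings of (+)-catechin are kept. Ring A of the upper unit is attached to C6 as an aroyl group, its carbonyl carbon (the future C4) is methylenated, ring B arrives with an aldehyde, and ring C is closed last by joining C2 to C3.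
- Enabling feature: C4 of the upper unit is doubly benzylic, bonded to C4a of the 7-oxygenated ring A and to C6 of the 5,7-dioxygenated ring A of catechin. A C3=C4 1,1-diarylethene is therefore strongly nucleophilic at C3 and its C4 cation is stabilized, while C2 can be an oxocarbenium carbon flanked by O1 and the para-oxygenated ring B.
- Stereochemistry: C2 and C3 of the lower unit come from (+)-catechin; C2 of the upper unit from a chiral Brønsted acid in the ring closure; C3 and C4 from syn hydroboration anti to the C2 aryl group.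
- Helpers: a bromine at C8 of catechin forces bond formation at C6; benzyl ethers mask all phenols and the lower 3-OH; all are removed in the last step.

Key step: step 6

Remark: the sense of induction of the chiral acid in step 6 cannot be assigned with certainty in advance; the catalyst enantiomer used is the one that a screen shows to lead to the 2S chromene.

**Route**

Step 1
Reactants: 1 (+)-catechin
Product: 2 5,7,3',4'-tetra-O-benzyl-(+)-catechin
Conditions: BnBr (4.4 equiv), K2CO3, DMF, 0 °C to rt, N2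
Reagents that add atoms: benzyl bromide, BrCc1ccccc1
Why: Williamson ether synthesis in which K2CO3 ionizes only the four phenols, so the secondary 3-OH stays free and the C2 and C3 stereocenters are untouched.

Step 2
Reactants: 2 5,7,3',4'-tetra-O-benzyl-(+)-catechin
Product: 3 3,5,7,3',4'-penta-O-benzyl-(+)-catechin
Conditions: NaH, BnBr, Bu4NI (cat.), DMF, 0 °C to rt
Reagents that add atoms: benzyl bromide, BrCc1ccccc1
Why: Williamson ether synthesis through the sodium alkoxide; the ether keeps the 3-OH from forming esters in step 4 or acetals in step 6.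

Step 3
Reactants: 3 3,5,7,3',4'-penta-O-benzyl-(+)-catechin
Product: 4 8-bromo-3,5,7,3',4'-penta-O-benzyl-(+)-catechin
Conditions: NBS (1.0 equiv), CH2Cl2, −78 °C to 0 °C
Reagents that add atoms: N-bromosuccinimide, O=C1CCC(=O)N1Br
Why: Electrophilic aromatic bromination, which should go to C8 because C6 is flanked by two benzyloxy groups, a preference well established for benzylated catechins; the bromine blocks C8 until step 8.

Step 4
Reactants: 4 8-bromo-3,5,7,3',4'-penta-O-benzyl-(+)-catechin; 5 4-(benzyloxy)-2-hydroxybenzoic acid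
Product: 8 6-[4-(benzyloxy)-2-hydroxybenzoyl]-8-bromo-3,5,7,3',4'-penta-O-benzyl-(+)-catechin, via mixed trifluoroacetic anhydride 6 (not isolated), via ketone aryl trifluoroacetate 7 (not isolated)
Conditions: (CF3CO)2O (4 equiv), CH2Cl2, 0 °C to rt; concentrate; then MeOH/THF, rt
Reagents that add atoms: none
Why: Friedel–Crafts acylation by a mixed trifluoroacetic anhydride; C6 is the only free position of the most electron-rich ring, so the aryl–carbonyl bond that becomes the C4–C6 interflavan bond should form there, and the ortho trifluoroacetate is lost by methanolysis.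

Step 5
Reactants: 8 6-[4-(benzyloxy)-2-hydroxybenzoyl]-8-bromo-3,5,7,3',4'-penta-O-benzyl-(+)-catechin
Product: 10 6-{1-[4-(benzyloxy)-2-hydroxyphenyl]ethenyl}-8-bromo-3,5,7,3',4'-penta-O-benzyl-(+)-catechin, via tertiary carbinol 9 (not isolated)
Conditions: MeMgBr (6 equiv), THF, 0 °C to 50 °C; aq NH4Cl; then PPTS (cat.), toluene, 60 °C
Reagents that add atoms: methylmagnesium bromide, C[Mg]Br
Why: Grignard addition to the ketone followed by acid-catalysed E1 dehydration of the tertiary diarylcarbinol, which ionizes readily because both aryl groups are electron-rich; the methyl carbon becomes C3 of the upper unit.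

Step 6
Reactants: 10 6-{1-[4-(benzyloxy)-2-hydroxyphenyl]ethenyl}-8-bromo-3,5,7,3',4'-penta-O-benzyl-(+)-catechin; 11 3,4-bis(benzyloxy)benzaldehyde
Product: 15 (2S)-7-(benzyloxy)-2-[3,4-bis(benzyloxy)phenyl]-4-[8-bromo-3,5,7,3',4'-penta-O-benzyl-(+)-catechin-6-yl]-2H-chromene, via hemiacetal 12 (not isolated), via oxocarbenium ion 13 (not isolated), via C4 carbenium ion 14 (not isolated)
Conditions: 3,3'-bis(2,4,6-triisopropylphenyl)-1,1'-bi-2-naphthol N-triflylphosphoramide (10 mol%, enantiomer giving 15), molecular sieves 5 Å, toluene, −40 °C to −10 °C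
Reagents that add atoms: none
Why: Proposed new method: phenol 10 and aldehyde 11 should condense reversibly to hemiacetal 12, which the strong chiral acid ionizes to the O-aryl oxocarbenium ion 13 held as a contact ion pair with the phosphoramide anion; the terminal alkene carbon (C3) then attacks the oxocarbenium carbon (C2), and the C4 carbenium ion 14, stabilized by the para-oxygenated ring A and the trioxygenated catechin ring, loses a C3 proton to give the conjugated C3=C4 chromene 15. The closest known reaction types are the acid-catalysed Prins cyclization of homoallylic alcohols with aldehydes, its enantioselective variants with confined chiral Brønsted acids, and the chiral N-triflylphosphoramide ion-pair catalysis that gives 2,4-diaryl-2H-chromenes from triarylallyl cations; new here is a phenol as the hydroxy component and a 1,1-diarylethene as the π-nucleophile in an enantiocontrolled version. Ring C closes in a 6-endo-trig mode with respect to the alkene, the only closure open to this homoallylic phenol, since the two aryl donors on C4 polarize the alkene toward C3 and no hydrogen is available for an exocyclic elimination. The single new stereocenter C2 is set by the chiral counteranion, which shields one face of the planar oxocarbenium ion; the remote catechin stereocenters are not expected to bias it, and because the two C2 epimers are diastereomers a minor one should be removable by chromatography. The step needs cyclization to outrun intermolecular dimerization of the alkene and the product to keep its configuration, which the twisted, doubly ortho-substituted catechin ring and the low temperature should secure.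

Step 7
Reactants: 15 (2S)-7-(benzyloxy)-2-[3,4-bis(benzyloxy)phenyl]-4-[8-bromo-3,5,7,3',4'-penta-O-benzyl-(+)-catechin-6-yl]-2H-chromene
Product: 17 7,3',4'-tri-O-benzylfisetinidol-(4α→6)-8-bromo-3,5,7,3',4'-penta-O-benzylcatechin (upper unit 2R,3S,4S with free 3-OH; lower unit 2R,3S), via C3 alkylborane 16 (not isolated)
Conditions: BH3·THF (3 equiv), THF, 0 °C to rt; then aq NaOH, H2O2, 0 °C to rt
Reagents that add atoms: hydrogen peroxide, OO
Why: Hydroboration–oxidation, in which borane should add syn from the face opposite the C2 aryl group with boron at the less substituted C3 and hydrogen at C4, and oxidation goes with retention, so the 3-OH ends trans to the C2 aryl group and cis to the new C4–H, which is the 2,3-trans-3,4-trans upper unit.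

Step 8
Reactants: 17 7,3',4'-tri-O-benzylfisetinidol-(4α→6)-8-bromo-3,5,7,3',4'-penta-O-benzylcatechin
Product: 18 fisetinidol-(4α→6)-catechin (target; upper unit 2R,3S,4S; lower unit 2R,3S)
Conditions: H2 (1 atm), Pd(OH)2/C, NaOAc, THF/MeOH/H2O, rt
Reagents that add atoms: none
Why: Catalytic hydrogenolysis should cleave the eight benzyl ethers and the aryl C–Br bond in one operation with acetate taking up the HBr, while the ring C–O bonds and the acid-stable 5-deoxy interflavan bond are expected to survive as in related benzylated oligoflavanoids.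

**Compound list**

1 | (+)-catechin, (2R,3S)-2-(3,4-dihydroxyphenyl)chromane-3,5,7-triol | c1c(O)cc2c(c1O)C[C@H](O)[C@@H](c1ccc(O)c(O)c1)O2 | starting material
2 | 5,7,3',4'-tetra-O-benzyl-(+)-catechin | c1c(OCc3ccccc3)cc2c(c1OCc3ccccc3)C[C@H](O)[C@@H](c1ccc(OCc3ccccc3)c(OCc3ccccc3)c1)O2 | intermediate
3 | 3,5,7,3',4'-penta-O-benzyl-(+)-catechin | c1c(OCc3ccccc3)cc2c(c1OCc3ccccc3)C[C@H](OCc3ccccc3)[C@@H](c1ccc(OCc3ccccc3)c(OCc3ccccc3)c1)O2 | intermediate
4 | 8-bromo-3,5,7,3',4'-penta-O-benzyl-(+)-catechin | c1c(OCc3ccccc3)c(Br)c2c(c1OCc3ccccc3)C[C@H](OCc3ccccc3)[C@@H](c1ccc(OCc3ccccc3)c(OCc3ccccc3)c1)O2 | intermediate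
5 | 4-(benzyloxy)-2-hydroxybenzoic acid | OC(=O)c1ccc(OCc2ccccc2)cc1O | starting material
6 | 4-(benzyloxy)-2-(trifluoroacetoxy)benzoic trifluoroacetic anhydride | O=C(OC(=O)C(F)(F)F)c1ccc(OCc2ccccc2)cc1OC(=O)C(F)(F)F | intermediate
7 | 6-[4-(benzyloxy)-2-(trifluoroacetoxy)benzoyl]-8-bromo-3,5,7,3',4'-penta-O-benzyl-(+)-catechin | FC(F)(F)C(=O)Oc1cc(OCc4ccccc4)ccc1C(=O)c1c(OCc3ccccc3)c(Br)c2c(c1OCc3ccccc3)C[C@H](OCc3ccccc3)[C@@H](c1ccc(OCc3ccccc3)c(OCc3ccccc3)c1)O2 | intermediate
8 | 6-[4-(benzyloxy)-2-hydroxybenzoyl]-8-bromo-3,5,7,3',4'-penta-O-benzyl-(+)-catechin | Oc1cc(OCc4ccccc4)ccc1C(=O)c1c(OCc3ccccc3)c(Br)c2c(c1OCc3ccccc3)C[C@H](OCc3ccccc3)[C@@H](c1ccc(OCc3ccccc3)c(OCc3ccccc3)c1)O2 | intermediate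
9 | 6-{1-[4-(benzyloxy)-2-hydroxyphenyl]-1-hydroxyethyl}-8-bromo-3,5,7,3',4'-penta-O-benzyl-(+)-catechin (both epimers at the carbinol carbon) | Oc1cc(OCc4ccccc4)ccc1C(C)(O)c1c(OCc3ccccc3)c(Br)c2c(c1OCc3ccccc3)C[C@H](OCc3ccccc3)[C@@H](c1ccc(OCc3ccccc3)c(OCc3ccccc3)c1)O2 | intermediate
10 | 6-{1-[4-(benzyloxy)-2-hydroxyphenyl]ethenyl}-8-bromo-3,5,7,3',4'-penta-O-benzyl-(+)-catechin | Oc1cc(OCc4ccccc4)ccc1C(=C)c1c(OCc3ccccc3)c(Br)c2c(c1OCc3ccccc3)C[C@H](OCc3ccccc3)[C@@H](c1ccc(OCc3ccccc3)c(OCc3ccccc3)c1)O2 | intermediate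
11 | 3,4-bis(benzyloxy)benzaldehyde | O=Cc1ccc(OCc2ccccc2)c(OCc2ccccc2)c1 | starting material
12 | hemiacetal from the phenol oxygen of 10 and the aldehyde carbon of 11 (both epimers) | OC(c5ccc(OCc6ccccc6)c(OCc6ccccc6)c5)Oc1cc(OCc4ccccc4)ccc1C(=C)c1c(OCc3ccccc3)c(Br)c2c(c1OCc3ccccc3)C[C@H](OCc3ccccc3)[C@@H](c1ccc(OCc3ccccc3)c(OCc3ccccc3)c1)O2 | intermediate
13 | O-aryl oxocarbenium ion formed from 12 by loss of water | [O+](=Cc5ccc(OCc6ccccc6)c(OCc6ccccc6)c5)c1cc(OCc4ccccc4)ccc1C(=C)c1c(OCc3ccccc3)c(Br)c2c(c1OCc3ccccc3)C[C@H](OCc3ccccc3)[C@@H](c1ccc(OCc3ccccc3)c(OCc3ccccc3)c1)O2 | intermediate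
14 | (2S)-7-(benzyloxy)-2-[3,4-bis(benzyloxy)phenyl]-4-[8-bromo-penta-O-benzylcatechin-6-yl]chroman-4-ylium ion | c1ccccc1COc1ccc2c(c1)O[C@H](c1ccc(OCc3ccccc3)c(OCc3ccccc3)c1)C[C+]2c1c(OCc3ccccc3)c(Br)c2c(c1OCc3ccccc3)C[C@H](OCc3ccccc3)[C@@H](c1ccc(OCc3ccccc3)c(OCc3ccccc3)c1)O2 | intermediate
15 | (2S)-7-(benzyloxy)-2-[3,4-bis(benzyloxy)phenyl]-4-[8-bromo-3,5,7,3',4'-penta-O-benzyl-(+)-catechin-6-yl]-2H-chromene | c1ccccc1COc1ccc2c(c1)O[C@H](c1ccc(OCc3ccccc3)c(OCc3ccccc3)c1)C=C2c1c(OCc3ccccc3)c(Br)c2c(c1OCc3ccccc3)C[C@H](OCc3ccccc3)[C@@H](c1ccc(OCc3ccccc3)c(OCc3ccccc3)c1)O2 | intermediate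
16 | C3 alkylborane of 15 (boron at C3 trans to the C2 aryl group, hydrogen at C4 cis to boron) | c1ccccc1COc1ccc2c(c1)O[C@H](c1ccc(OCc3ccccc3)c(OCc3ccccc3)c1)[C@@H](B)[C@@H]2c1c(OCc3ccccc3)c(Br)c2c(c1OCc3ccccc3)C[C@H](OCc3ccccc3)[C@@H](c1ccc(OCc3ccccc3)c(OCc3ccccc3)c1)O2 | intermediate
17 | 7,3',4'-tri-O-benzylfisetinidol-(4α→6)-8-bromo-3,5,7,3',4'-penta-O-benzylcatechin (upper unit 2R,3S,4S; lower unit 2R,3S) | c1ccccc1COc1ccc2c(c1)O[C@H](c1ccc(OCc3ccccc3)c(OCc3ccccc3)c1)[C@@H](O)[C@@H]2c1c(OCc3ccccc3)c(Br)c2c(c1OCc3ccccc3)C[C@H](OCc3ccccc3)[C@@H](c1ccc(OCc3ccccc3)c(OCc3ccccc3)c1)O2 | intermediate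
18 | fisetinidol-(4α→6)-catechin (upper unit 2R,3S,4S; lower unit 2R,3S) | Oc1ccc2c(c1)O[C@H](c1ccc(O)c(O)c1)[C@@H](O)[C@@H]2c1c(O)cc2c(c1O)C[C@H](O)[C@@H](c1ccc(O)c(O)c1)O2 | target

**Step count and risks**

Total step count: 8. Longest linear sequence: 8 steps, from (+)-catechin; compounds 5 and 11 are purchased.

Steps most likely to fail:

Step 6. The chiral acid may fail to differentiate the faces of the oxocarbenium ion, or may turn over poorly with this large substrate, and reversible protonation of the diarylethene may divert material to oligomers. The fallback closes ring C through O1–C2 by known ion-pair catalysis; it sets out from 4 and 11 and comes back at 15. Iodination of 4 at C6 (N-iodosuccinimide, cat. CF3CO2H, CH2Cl2) should give 8-bromo-6-iodo-3,5,7,3',4'-penta-O-benzyl-(+)-catechin F1. Claisen–Schmidt condensation of 11 with commercial 1-[4-(benzyloxy)-2-hydroxyphenyl]ethanone (KOH, EtOH) should give (E)-1-[4-(benzyloxy)-2-hydroxyphenyl]-3-[3,4-bis(benzyloxy)phenyl]prop-2-en-1-one F2. Iodine–magnesium exchange of F1 (iPrMgCl·LiCl, THF, −40 °C, the C–Br bond being left), transmetalation with CeCl3 and 1,2-addition to the magnesium phenoxide of F2 should give the tertiary allylic alcohol F3. The N-triflylphosphoramide enantiomer that delivers the 2S chromene (toluene, −78 °C) should ionize F3 to a 1,1,3-triarylallyl cation, whose phenol attacks C2 within the chiral ion pair to give 15.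

Step 4. Acylation at the bromine-deactivated, doubly ortho-substituted C6 may be sluggish, and forcing it may cause acid-induced loss or migration of benzyl groups. The fallback replaces the electrophilic acylation by an organometallic addition; it sets out from 4 and comes back at 8. 8-Bromo-6-iodo-3,5,7,3',4'-penta-O-benzyl-(+)-catechin F1 (made as above) is converted to the arylmagnesium chloride (iPrMgCl·LiCl, THF, −40 °C) and added to the magnesium phenoxide of commercial 4-(benzyloxy)-2-hydroxybenzaldehyde to give the diarylmethanol [4-(benzyloxy)-2-hydroxyphenyl][8-bromo-penta-O-benzylcatechin-6-yl]methanol F4, which MnO2 (CH2Cl2, rt) should oxidize to 8.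

Step 5. The methyl nucleophile may fail to add to a carbonyl group that is shielded by two ortho benzyloxy groups and deactivated by the ortho magnesium phenoxide. The fallback replaces addition–elimination by a titanium carbene olefination; it sets out from 8 and comes back at 10. Silylation (TBSCl, imidazole, DMF) should give the tert-butyldimethylsilyl ether of 8 F5, Petasis methylenation (Cp2TiMe2, toluene, 70 °C) the tert-butyldimethylsilyl ether of 10 F6, and Bu4NF (THF, 0 °C) should then free the phenol to give 10.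

**Further compounds**

F1 | step 6 | 8-bromo-6-iodo-3,5,7,3',4'-penta-O-benzyl-(+)-catechin | Ic1c(OCc3ccccc3)c(Br)c2c(c1OCc3ccccc3)C[C@H](OCc3ccccc3)[C@@H](c1ccc(OCc3ccccc3)c(OCc3ccccc3)c1)O2
F2 | step 6 | (E)-1-[4-(benzyloxy)-2-hydroxyphenyl]-3-[3,4-bis(benzyloxy)phenyl]prop-2-en-1-one | O=C(/C=C/c1ccc(OCc2ccccc2)c(OCc2ccccc2)c1)c1ccc(OCc2ccccc2)cc1O
F3 | step 6 | (E)-1-[4-(benzyloxy)-2-hydroxyphenyl]-3-[3,4-bis(benzyloxy)phenyl]-1-[8-bromo-penta-O-benzylcatechin-6-yl]prop-2-en-1-ol (both epimers at the carbinol carbon) | Oc1cc(OCc4ccccc4)ccc1C(O)(/C=C/c5ccc(OCc6ccccc6)c(OCc6ccccc6)c5)c1c(OCc3ccccc3)c(Br)c2c(c1OCc3ccccc3)C[C@H](OCc3ccccc3)[C@@H](c1ccc(OCc3ccccc3)c(OCc3ccccc3)c1)O2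
F4 | step 4 | [4-(benzyloxy)-2-hydroxyphenyl][8-bromo-penta-O-benzylcatechin-6-yl]methanol (both epimers at the carbinol carbon) | Oc1cc(OCc4ccccc4)ccc1C(O)c1c(OCc3ccccc3)c(Br)c2c(c1OCc3ccccc3)C[C@H](OCc3ccccc3)[C@@H](c1ccc(OCc3ccccc3)c(OCc3ccccc3)c1)O2
F5 | step 5 | tert-butyldimethylsilyl ether of 8 | CC(C)(C)[Si](C)(C)Oc1cc(OCc4ccccc4)ccc1C(=O)c1c(OCc3ccccc3)c(Br)c2c(c1OCc3ccccc3)C[C@H](OCc3ccccc3)[C@@H](c1ccc(OCc3ccccc3)c(OCc3ccccc3)c1)O2
F6 | step 5 | tert-butyldimethylsilyl ether of 10 | CC(C)(C)[Si](C)(C)Oc1cc(OCc4ccccc4)ccc1C(=C)c1c(OCc3ccccc3)c(Br)c2c(c1OCc3ccccc3)C[C@H](OCc3ccccc3)[C@@H](c1ccc(OCc3ccccc3)c(OCc3ccccc3)c1)O2
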